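The γ-lactone ring (O1, C2=O, C3 carbinol, C4, C5) is disconnected at C4–C5. The key step exploits the O1–C5H2–C4H(CH2Ar) array: O1–C5H2 is read as an acyloxymethyl radical and the C4 arylmethyl group as a styrene. An open-chain iodomethyl (R,E)-2-hydroxy-4-arylbut-3-enoate is closed by a 5-exo radical cyclisation. This forms the lactone ring, the C4–C5 bond, the benzylic CH2 and the C4 stereocentre in one operation, with the lone C3 carbinol centre directing C4 (3,4-trans). C3 is then rebuilt: the hydroxy lactone dianion is benzylated anti to the C4 side chain, and hydrogenolysis frees both phenols.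

Key step: step 4

Remark: Ar = 4-(benzyloxy)-3-methoxyphenyl; compounds 1, 2 and 8 and all reagents are taken to be commercial.

Step 1
Reactants: 1 4-(benzyloxy)-3-methoxybenzaldehyde; 2 pyruvic acid
Product: 3 (E)-4-[4-(benzyloxy)-3-methoxyphenyl]-2-oxobut-3-enoic acid
Conditions: KOH, MeOH, 0 °C to rt; then aq. HCl
Reagents that add atoms: none
Why: Claisen–Schmidt (crossed aldol) condensation of the non-enolisable aldehyde with the methyl group of pyruvate, in which precipitation of the potassium salt of the E enone acid should drive dehydration and prevent further reaction.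

Step 2
Reactants: 3 (E)-4-[4-(benzyloxy)-3-methoxyphenyl]-2-oxobut-3-enoic acid
Product: 4 (2R,3E)-4-[4-(benzyloxy)-3-methoxyphenyl]-2-hydroxybut-3-enoic acid
Conditions: D-lactate dehydrogenase (Staphylococcus epidermidis), NADH (cat.), formate dehydrogenase (Candida boidinii), HCO2Na, Tris buffer pH 7.5, 5% DMSO, rt; then aq. HCl to pH 2
Reagents that add atoms: none
Why: Enzymatic asymmetric ketone reduction with cofactor recycling, in which a D-specific 2-hydroxy acid dehydrogenase delivers hydride to the face of the 2-oxo acid that gives the (R)-carbinol and leaves the conjugated C=C and the benzyl ether untouched.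

Step 3
Reactants: 4 (2R,3E)-4-[4-(benzyloxy)-3-methoxyphenyl]-2-hydroxybut-3-enoic acid
Product: 6 iodomethyl (2R,3E)-4-[4-(benzyloxy)-3-methoxyphenyl]-2-hydroxybut-3-enoate, via chloromethyl ester 5 (not isolated)
Conditions: ClCH2OSO2Cl, NaHCO3, Bu4NHSO4 (cat.), CH2Cl2/H2O, 0 °C to rt; organic phase dried and concentrated; then NaI, acetone, rt, dark
Reagents that add atoms: chloromethyl chlorosulfate ClCOS(=O)(=O)Cl; sodium iodide [Na+].[I-]
Why: Phase-transfer O-alkylation of the carboxylate (far more nucleophilic than the neutral secondary alcohol) followed by Finkelstein halide exchange, under conditions too weakly basic to enolise or isomerise the C2–H centre.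

Step 4
Reactants: 6 iodomethyl (2R,3E)-4-[4-(benzyloxy)-3-methoxyphenyl]-2-hydroxybut-3-enoate
Product: 7 (3R,4S)-4-[4-(benzyloxy)-3-methoxybenzyl]-3-hydroxydihydrofuran-2(3H)-one
Conditions: Bu3SnH (1.3 equiv) and AIBN (0.2 equiv) in toluene added by syringe pump over 8 h to 6 in toluene (0.005 M), 100 °C
Reagents that add atoms: none
Why: Bu3Sn• abstracts iodine from 6 to give the acyloxymethyl radical at C5 (O1–CH2•), which adds through the s-cis ester rotamer to C4 of the styrene in a 5-exo-trig closure of the γ-lactone ring, and the benzylic radical left on the ArCH carbon is reduced by Bu3SnH, so that ring, C4–C5 bond, ArCH2 side chain and C4 stereocentre arise together. The closest known reaction type is the tin hydride-mediated cyclisation of halomethyl esters of but-3-enoic acids to γ-butyrolactones (ester-tethered 5-exo radical cyclisation). Regioselectivity (5-exo over 6-endo) is secured by the aryl group, since only attack at C4 gives a benzylic radical. C4 is controlled by the C3 carbinol centre: in the favoured transition state the C3–H eclipses the alkene (inside position), the chain running through C2 attacks the alkene face anti to the hydroxyl, and the new ArCH group should end up trans to OH, i.e. (3R,4S); any Z isomer formed by reversible stannyl radical addition should converge on the same isomer because allylic 1,3-strain enforces the same conformer even more strongly. The step also needs cyclisation to outrun reduction of the acyloxymethyl radical, which high dilution, slow addition of Bu3SnH and 100 °C (fast ester rotamer exchange) should secure; any 3,4-cis isomer is removed here by chromatography because it carries the wrong C4 configuration.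

Step 5
Reactants: 8 [4-(benzyloxy)-3-methoxyphenyl]methanol
Product: 9 1-(benzyloxy)-4-(bromomethyl)-2-methoxybenzene
Conditions: PBr3 (0.4 equiv), Et2O, 0 °C
Reagents that add atoms: phosphorus tribromide BrP(Br)Br
Why: Conversion of an electron-rich benzylic alcohol into the bromide by nucleophilic substitution of its phosphite ester, a reaction that should be fast and clean at 0 °C.

Step 6
Reactants: 7 (3R,4S)-4-[4-(benzyloxy)-3-methoxybenzyl]-3-hydroxydihydrofuran-2(3H)-one; 9 1-(benzyloxy)-4-(bromomethyl)-2-methoxybenzene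
Product: 10 (3S,4S)-3,4-bis[4-(benzyloxy)-3-methoxybenzyl]-3-hydroxydihydrofuran-2(3H)-one
Conditions: LiN(iPr)2 (2.3 equiv), THF, −78 °C to −30 °C; then 9, −78 °C to −20 °C; aq. NH4Cl
Reagents that add atoms: none
Why: Alkylation of the lithium alkoxide enolate (dianion) of an α-hydroxy lactone, in which C3 becomes trigonal and the bromide should approach anti to the C4 arylmethyl group, placing the new benzyl trans to it and the hydroxyl cis, i.e. the (3S,4S) configuration, whatever the C3 configuration of 7.

Step 7
Reactants: 10 (3S,4S)-3,4-bis[4-(benzyloxy)-3-methoxybenzyl]-3-hydroxydihydrofuran-2(3H)-one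
Product: 11 (3S,4S)-3-hydroxy-3,4-bis(4-hydroxy-3-methoxybenzyl)dihydrofuran-2(3H)-one
Conditions: H2 (1 atm), 10% Pd/C, EtOAc/MeOH, rt
Reagents that add atoms: none
Why: Catalytic hydrogenolysis of the two aryl benzyl ethers over palladium on carbon, which should leave the lactone, the tertiary (non-benzylic) alcohol and both stereocentres unchanged.

Compound list
1 | 4-(benzyloxy)-3-methoxybenzaldehyde | COc1cc(C=O)ccc1OCc1ccccc1 | starting material
2 | pyruvic acid | CC(=O)C(=O)O | starting material
3 | (E)-4-[4-(benzyloxy)-3-methoxyphenyl]-2-oxobut-3-enoic acid | COc1cc(/C=C/C(=O)C(=O)O)ccc1OCc1ccccc1 | intermediate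
4 | (2R,3E)-4-[4-(benzyloxy)-3-methoxyphenyl]-2-hydroxybut-3-enoic acid | COc1cc(/C=C/[C@@H](O)C(=O)O)ccc1OCc1ccccc1 | intermediate
5 | chloromethyl (2R,3E)-4-[4-(benzyloxy)-3-methoxyphenyl]-2-hydroxybut-3-enoate | COc1cc(/C=C/[C@@H](O)C(=O)OCCl)ccc1OCc1ccccc1 | intermediate
6 | iodomethyl (2R,3E)-4-[4-(benzyloxy)-3-methoxyphenyl]-2-hydroxybut-3-enoate | COc1cc(/C=C/[C@@H](O)C(=O)OCI)ccc1OCc1ccccc1 | intermediate
7 | (3R,4S)-4-[4-(benzyloxy)-3-methoxybenzyl]-3-hydroxydihydrofuran-2(3H)-one | COc1cc(C[C@H]2COC(=O)[C@@H]2O)ccc1OCc1ccccc1 | intermediate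
8 | [4-(benzyloxy)-3-methoxyphenyl]methanol | COc1cc(CO)ccc1OCc1ccccc1 | starting material
9 | 1-(benzyloxy)-4-(bromomethyl)-2-methoxybenzene | COc1cc(CBr)ccc1OCc1ccccc1 | intermediate
10 | (3S,4S)-3,4-bis[4-(benzyloxy)-3-methoxybenzyl]-3-hydroxydihydrofuran-2(3H)-one | COc1cc(C[C@H]2COC(=O)[C@]2(O)Cc2ccc(OCc3ccccc3)c(OC)c2)ccc1OCc1ccccc1 | intermediate
11 | (3S,4S)-3-hydroxy-3,4-bis(4-hydroxy-3-methoxybenzyl)dihydrofuran-2(3H)-one | COc1cc(C[C@H]2COC(=O)[C@]2(O)Cc2ccc(O)c(OC)c2)ccc1O | target

Total step count: 7. Longest linear sequence: 6 (steps 1, 2, 3, 4, 6, 7); step 5 is a one-step side branch.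

Steps most likely to fail

1. Step 4. The acyloxymethyl radical may be reduced by Bu3SnH before it cyclises, because the ester rests in the unreactive s-trans rotamer, or the facial selectivity at C4 may be poor. The fallback keeps the same C4–C5 ring closure but runs it through a silicon tether on the C3 oxygen; it sets out from 3 and returns at 10. Because the tether now runs through the C3 oxygen and not through C2, the sense of 1,2-induction reverses, so the S carbinol series is used. Compound 3 is reduced with a lactate dehydrogenase (chosen from a panel to give the S carbinol) under the recycling conditions of step 2 to (2S,3E)-4-[4-(benzyloxy)-3-methoxyphenyl]-2-hydroxybut-3-enoic acid F1. MeI, KHCO3, DMF then gives methyl (2S,3E)-4-[4-(benzyloxy)-3-methoxyphenyl]-2-hydroxybut-3-enoate F2. BrCH2SiMe2Cl, imidazole, CH2Cl2, 0 °C gives methyl (2S,3E)-4-[4-(benzyloxy)-3-methoxyphenyl]-2-{[(bromomethyl)dimethylsilyl]oxy}but-3-enoate F3. Bu3SnH, AIBN, benzene, 80 °C closes the C4–C5 bond by a 5-exo-trig cyclisation of the α-silyl radical, with no rotamer barrier. This should give methyl (4R,5S)-4-[4-(benzyloxy)-3-methoxybenzyl]-2,2-dimethyl-1,2-oxasilolane-5-carboxylate F4, with the arylmethyl group trans to the ester. Tamao–Fleming oxidation (H2O2, KF, KHCO3, THF/MeOH) gives methyl (2S,3S)-3-[4-(benzyloxy)-3-methoxybenzyl]-2,4-dihydroxybutanoate F5. This should lactonise in the flask to (3S,4S)-4-[4-(benzyloxy)-3-methoxybenzyl]-3-hydroxydihydrofuran-2(3H)-one F6, the C3 epimer of 7 with the same C4 configuration. F6 and 9 under the conditions of step 6 give 10, because C3 is trigonal in the enolate.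

2. Step 6. The alkoxide may be O-alkylated, the alkoxide-bearing lactone may enolise incompletely, or facial selectivity may erode. The fallback alkylates a mono-enolate of the O-silylated lactone; it sets out from 7 and returns at 10. tBuMe2SiOTf, 2,6-lutidine, CH2Cl2, 0 °C gives (3R,4S)-4-[4-(benzyloxy)-3-methoxybenzyl]-3-[(tert-butyldimethylsilyl)oxy]dihydrofuran-2(3H)-one F7. LiN(iPr)2, THF, −78 °C, then 9, should alkylate anti to the C4 group to give (3S,4S)-3,4-bis[4-(benzyloxy)-3-methoxybenzyl]-3-[(tert-butyldimethylsilyl)oxy]dihydrofuran-2(3H)-one F8. Bu4NF, AcOH, THF then gives 10.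

3. Step 2. The enzyme may not turn over the bulky benzyloxy-substituted keto acid, or the substrate may be too insoluble in buffer. The fallback replaces biocatalysis by homogeneous asymmetric hydrogenation; it sets out from 3, returns at 4 and makes no new compound (F0). The ketone is hydrogenated with H2 and the divalent ruthenium bisphosphine complex [RuCl(C6H6)(SunPhos)]Cl, using the ligand antipode that delivers the R acid, in THF. This catalyst type reduces C=O in preference to the conjugated C=C of 2-oxo-4-arylbut-3-enoic acids. The optical purity of 4 would then be raised by crystallisation.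

Further compounds
F1 | step 4 | (2S,3E)-4-[4-(benzyloxy)-3-methoxyphenyl]-2-hydroxybut-3-enoic acid | COc1cc(/C=C/[C@H](O)C(=O)O)ccc1OCc1ccccc1
F2 | step 4 | methyl (2S,3E)-4-[4-(benzyloxy)-3-methoxyphenyl]-2-hydroxybut-3-enoate | COc1cc(/C=C/[C@H](O)C(=O)OC)ccc1OCc1ccccc1
F3 | step 4 | methyl (2S,3E)-4-[4-(benzyloxy)-3-methoxyphenyl]-2-{[(bromomethyl)dimethylsilyl]oxy}but-3-enoate | COc1cc(/C=C/[C@H](O[Si](C)(C)CBr)C(=O)OC)ccc1OCc1ccccc1
F4 | step 4 | methyl (4R,5S)-4-[4-(benzyloxy)-3-methoxybenzyl]-2,2-dimethyl-1,2-oxasilolane-5-carboxylate | COC(=O)[C@H]1O[Si](C)(C)C[C@@H]1Cc1ccc(OCc2ccccc2)c(OC)c1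
F5 | step 4 | methyl (2S,3S)-3-[4-(benzyloxy)-3-methoxybenzyl]-2,4-dihydroxybutanoate | COC(=O)[C@@H](O)[C@H](CO)Cc1ccc(OCc2ccccc2)c(OC)c1
F6 | step 4 | (3S,4S)-4-[4-(benzyloxy)-3-methoxybenzyl]-3-hydroxydihydrofuran-2(3H)-one | COc1cc(C[C@H]2COC(=O)[C@H]2O)ccc1OCc1ccccc1
F7 | step 6 | (3R,4S)-4-[4-(benzyloxy)-3-methoxybenzyl]-3-[(tert-butyldimethylsilyl)oxy]dihydrofuran-2(3H)-one | COc1cc(C[C@H]2COC(=O)[C@@H]2O[Si](C)(C)C(C)(C)C)ccc1OCc1ccccc1
F8 | step 6 | (3S,4S)-3,4-bis[4-(benzyloxy)-3-methoxybenzyl]-3-[(tert-butyldimethylsilyl)oxy]dihydrofuran-2(3H)-one | COc1cc(C[C@H]2COC(=O)[C@]2(O[Si](C)(C)C(C)(C)C)Cc2ccc(OCc3ccccc3)c(OC)c2)ccc1OCc1ccccc1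
F0 | step 2 | none | none
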